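**Retrosynthetic overview**

1. No ring is formed. The fully substituted benzene ring is bought at the o-quinone oxidation level as tetrabromo-1,2-benzoquinone (1), which supplies all three bromines and both oxygens.
2. Key disconnection, aryl–CH2. The catechol ring carbon and the sulfone α-carbon are both natural donors, so the ring is used in its oxidised, polarity-reversed form. C4 of 1 is an acceptor (a vinylogous acyl bromide) and is attacked by the soft enolate of methyl 2-(methylsulfonyl)acetate (2).
3. The substitution product, quinone 3, sits in the flask as its sodium salt 4 and is reduced there to the catechol ester 5.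
4. The ester is a traceless activating group: hydrolysis to acid 6 and loss of CO2 give the target 7.

Assumption: the target has no stereocentre, so it is made as the single achiral compound drawn; the one stereocentre that appears on the way (in 5 and 6, racemic) is removed in step 2.

**Route**

Step 1
Reactants: 1 tetrabromo-1,2-benzoquinone (o-bromanil); 2 methyl 2-(methylsulfonyl)acetate
Product: 5 methyl 2-(2,3,6-tribromo-4,5-dihydroxyphenyl)-2-(methylsulfonyl)acetate (racemic), via tribromo-o-quinone ester 3 (not isolated), via sodium quinone-methide enolate 4 (not isolated)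
Conditions: 2 (2.1 equiv), NaH (2.1 equiv), THF, 0 °C; then 1 in THF added dropwise, −78 → 0 °C; then AcOH, aq. Na2S2O4, 0 °C → rt
Reagents that add atoms: methyl 2-(methylsulfonyl)acetate (compound 2), COC(=O)CS(C)(=O)=O
Why: Proposed new method: C4 of o-bromanil is the β-carbon of a bromo-enone, so the soft, doubly stabilised sodium enolate of 2 should add there and expel bromide (addition–elimination, nucleophilic vinylic substitution); the acidic product 3 is deprotonated at once by the second equivalent of enolate to the electron-rich anion 4, which blocks a second substitution, and dithionite then reduces the quinone level to the catechol; the closest known reaction types are displacement of halide from chloranil or 2,3-dichloro-1,4-naphthoquinone by malonate-type carbanions, C4/C5 substitution of tetrahalo-o-quinones by amines, and 1,4-addition of CH-acids to hindered o-quinones; the new stereocentre of 5 is formed racemic and is erased in step 2.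

Step 2
Reactants: 5 methyl 2-(2,3,6-tribromo-4,5-dihydroxyphenyl)-2-(methylsulfonyl)acetate
Product: 7 3,4,6-tribromo-5-[(methylsulfonyl)methyl]benzene-1,2-diol, via sulfonyl arylacetic acid 6 (not isolated)
Conditions: conc. HCl/AcOH (1:2), reflux, N2
Reagents that add atoms: none
Why: Acid-catalysed ester hydrolysis followed by thermal decarboxylation of the α-aryl-α-sulfonyl acetic acid 6 (malonic-type dealkoxycarbonylation, the developing carbanion being stabilised by the sulfone and the electron-poor tribromoaryl ring) removes the activating group and the only stereocentre, while the aryl bromides, catechol and sulfone are inert to hot aqueous acid under N2.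

**Compound list**

1 | 3,4,5,6-tetrabromocyclohexa-3,5-diene-1,2-dione (tetrabromo-1,2-benzoquinone, o-bromanil) | O=C1C(=O)C(Br)=C(Br)C(Br)=C1Br | starting material
2 | methyl 2-(methylsulfonyl)acetate | COC(=O)CS(C)(=O)=O | starting material
3 | methyl 2-(methylsulfonyl)-2-(2,5,6-tribromo-3,4-dioxocyclohexa-1,5-dien-1-yl)acetate (racemic) | COC(=O)C(S(C)(=O)=O)C1=C(Br)C(=O)C(=O)C(Br)=C1Br | intermediate
4 | sodium salt of 3, drawn as sodium 2,4,5-tribromo-3-[2-methoxy-1-(methylsulfonyl)-2-oxoethylidene]-6-oxocyclohexa-1,4-dien-1-olate | COC(=O)C(S(C)(=O)=O)=C1C(Br)=C([O-])C(=O)C(Br)=C1Br.[Na+] | intermediate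
5 | methyl 2-(2,3,6-tribromo-4,5-dihydroxyphenyl)-2-(methylsulfonyl)acetate (racemic) | COC(=O)C(S(C)(=O)=O)c1c(Br)c(O)c(O)c(Br)c1Br | intermediate
6 | 2-(2,3,6-tribromo-4,5-dihydroxyphenyl)-2-(methylsulfonyl)acetic acid (racemic) | OC(=O)C(S(C)(=O)=O)c1c(Br)c(O)c(O)c(Br)c1Br | intermediate
7 | 3,4,6-tribromo-5-[(methylsulfonyl)methyl]benzene-1,2-diol (achiral) | CS(=O)(=O)Cc1c(Br)c(O)c(O)c(Br)c1Br | target

**Totals**

Total step count: 2. Longest linear sequence: 2.

**Steps most likely to fail**

The route has only two steps. Both are listed, and the third entry is the in-flask reduction stage of step 1, which can fail independently of the C–C bond formation.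

1. Step 1, C–C bond formation (highest risk). Compound 1 is a strong one-electron oxidant. Electron transfer from the enolate (giving tetrabromocatechol and the oxidative dimer of 2) or addition at a carbonyl may beat substitution at C4. The fallback sets out from 2 and comes back to the route at 7. It keeps the same carbanion, replaces the quinone by an aryl halide that cannot oxidise it, and installs the bromines last.
   - Compound 2 is arylated with purchased 4-bromo-1,2-dimethoxybenzene using Pd(OAc)2, XPhos and K3PO4 in toluene at 100 °C (oxidative addition of the aryl bromide to zerovalent palladium, then C–C reductive elimination). This gives methyl 2-(3,4-dimethoxyphenyl)-2-(methylsulfonyl)acetate F1.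
   - LiOH in THF/water gives 2-(3,4-dimethoxyphenyl)-2-(methylsulfonyl)acetic acid F2. On acidification and warming it loses CO2 to give 1,2-dimethoxy-4-[(methylsulfonyl)methyl]benzene F3.
   - BBr3 in CH2Cl2 (−78 °C → rt) gives 4-[(methylsulfonyl)methyl]benzene-1,2-diol F4.
   - Br2 (3.3 equiv) in AcOH at rt, with NaHSO3 work-up, brominates the three free ring positions (each ortho or para to a hydroxyl) and gives 7.

2. Step 2, hydrolysis and decarboxylation. The methyl ester is flanked by a 2,6-dibromoaryl group and a sulfone, so acyl–oxygen hydrolysis may be slow. Long heating in acid also risks protodebromination. The fallback sets out from 1 and comes back to the route at 6. It uses a tert-butyl ester, which cleaves by alkyl–oxygen fission and is insensitive to crowding at the acyl carbon.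
   - Step 1 is run with purchased tert-butyl 2-(methylsulfonyl)acetate in place of 2.
   - It passes through tert-butyl 2-(methylsulfonyl)-2-(2,5,6-tribromo-3,4-dioxocyclohexa-1,5-dien-1-yl)acetate F5 and sodium 2,4,5-tribromo-3-[2-tert-butoxy-1-(methylsulfonyl)-2-oxoethylidene]-6-oxocyclohexa-1,4-dien-1-olate F6, neither isolated.
   - The isolated product is tert-butyl 2-(2,3,6-tribromo-4,5-dihydroxyphenyl)-2-(methylsulfonyl)acetate F7.
   - TFA/CH2Cl2 at rt gives 6, which loses CO2 on warming in toluene at 80 °C to give 7.

3. Step 1, in-flask reduction. The neutral form of 4 is a quinone methide tautomer. Dithionite, or the sulfite it forms, may add to the methide carbon, or the anion may be reduced only sluggishly. The fallback sets out from 4 and comes back to the route at 5, which is then carried on without isolation. It moves the reduction into strong acid with a metal-ion reductant and merges it with step 2.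
   - Compound 4 is quenched with cold dilute HCl only, and the neutral methyl 2-(2,3,6-tribromo-5-hydroxy-4-oxocyclohexa-2,5-dien-1-ylidene)-2-(methylsulfonyl)acetate F8 is isolated.
   - F8 is heated with SnCl2·2H2O in conc. HCl/AcOH at reflux. Divalent tin reduces it to 5 with no sulfur nucleophile present, and the same hot acid takes 5 through 6 to 7.

**Further compounds**

F1 | step 1 | methyl 2-(3,4-dimethoxyphenyl)-2-(methylsulfonyl)acetate (racemic) | COC(=O)C(S(C)(=O)=O)c1ccc(OC)c(OC)c1
F2 | step 1 | 2-(3,4-dimethoxyphenyl)-2-(methylsulfonyl)acetic acid (racemic) | OC(=O)C(S(C)(=O)=O)c1ccc(OC)c(OC)c1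
F3 | step 1 | 1,2-dimethoxy-4-[(methylsulfonyl)methyl]benzene | COc1ccc(CS(C)(=O)=O)cc1OC
F4 | step 1 | 4-[(methylsulfonyl)methyl]benzene-1,2-diol | CS(=O)(=O)Cc1ccc(O)c(O)c1
F5 | step 2 | tert-butyl 2-(methylsulfonyl)-2-(2,5,6-tribromo-3,4-dioxocyclohexa-1,5-dien-1-yl)acetate (racemic) | CC(C)(C)OC(=O)C(S(C)(=O)=O)C1=C(Br)C(=O)C(=O)C(Br)=C1Br
F6 | step 2 | sodium 2,4,5-tribromo-3-[2-tert-butoxy-1-(methylsulfonyl)-2-oxoethylidene]-6-oxocyclohexa-1,4-dien-1-olate | CC(C)(C)OC(=O)C(S(C)(=O)=O)=C1C(Br)=C([O-])C(=O)C(Br)=C1Br.[Na+]
F7 | step 2 | tert-butyl 2-(2,3,6-tribromo-4,5-dihydroxyphenyl)-2-(methylsulfonyl)acetate (racemic) | CC(C)(C)OC(=O)C(S(C)(=O)=O)c1c(Br)c(O)c(O)c(Br)c1Br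
F8 | step 1 | methyl 2-(2,3,6-tribromo-5-hydroxy-4-oxocyclohexa-2,5-dien-1-ylidene)-2-(methylsulfonyl)acetate | COC(=O)C(S(C)(=O)=O)=C1C(Br)=C(O)C(=O)C(Br)=C1Br
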